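**Retrosynthetic overview**
- Target ⇐ fourfold O‑deallylation ⇐ tetra‑O‑allyl chalcone ⇐ Claisen–Schmidt condensation of a chromenyl‑substituted benzaldehyde with 4'‑(allyloxy)‑2'‑hydroxyacetophenone.
- That benzaldehyde ⇐ Suzuki coupling (C3–aryl bond) of an (S)‑3‑bromo‑2‑aryl‑2H‑chromene with a 2‑(allyloxy)‑5‑formylphenyl pinacol boronate.
- 3‑Bromochromene ⇐ bromodecarboxylation ⇐ Pinnick oxidation ⇐ (S)‑2‑aryl‑2H‑chromene‑3‑carbaldehyde.
- Chromene‑3‑carbaldehyde ⇐ organocatalytic oxa‑Michael/aldol condensation of 4‑(allyloxy)salicylaldehyde with 4‑(allyloxy)cinnamaldehyde. This sets C2 and closes the pyran ring, the only ring formed; all benzene rings are bought.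
- Allyl ethers protect every phenol except the chelated 2'‑OH, because the free flav‑3‑ene tolerates neither acid, hydrogenolysis nor oxidants. From step 3 on, work below 60 °C and away from light.

Assumption: the target centre is (2S) as read from the SMILES (O1 > C3 > aryl > H); the sense of induction in step 3 follows the usual shielding model and is confirmed by chiral HPLC/CD on the first batch (the antipodal catalyst is used if it is reversed).

**Step 1**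
Reactants: 1 2,4‑dihydroxybenzaldehyde
Product: 2 4‑(allyloxy)‑2‑hydroxybenzaldehyde
Conditions: allyl bromide (1.05 equiv), K2CO3 (1.0 equiv), acetone, rt, 16 h
Reagents that add atoms: allyl bromide (C=CCBr)
Why: Williamson etherification in which the 2‑OH is held in a hydrogen bond to the formyl group, so the more acidic 4‑OH is alkylated selectively.

**Step 2**
Reactants: 3 (E)‑3‑(4‑hydroxyphenyl)prop‑2‑enal (p‑coumaraldehyde)
Product: 4 (E)‑3‑[4‑(allyloxy)phenyl]prop‑2‑enal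
Conditions: allyl bromide (1.2 equiv), K2CO3 (1.5 equiv), acetone, 50 °C, 6 h
Reagents that add atoms: allyl bromide (C=CCBr)
Why: Williamson etherification of the only phenol; the enal is untouched by carbonate in acetone.

**Step 3**
Reactants: 2 4‑(allyloxy)‑2‑hydroxybenzaldehyde; 4 (E)‑3‑[4‑(allyloxy)phenyl]prop‑2‑enal
Product: 6 (2S)‑7‑(allyloxy)‑2‑[4‑(allyloxy)phenyl]‑2H‑chromene‑3‑carbaldehyde, via 4‑hydroxychromane aldol adduct 5 (not isolated)
Conditions: 4 (1.2 equiv), (R)‑2‑[diphenyl(trimethylsilyloxy)methyl]pyrrolidine (20 mol %), 2‑nitrobenzoic acid (20 mol %), 4 Å MS, toluene, rt, 48–72 h, dark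
Reagents that add atoms: none
Why: Iminium/enamine domino oxa‑Michael–aldol condensation in which the phenol of 2 adds to the β‑carbon of the E‑iminium ion of 4 on the face away from the CPh2(OSiMe3) group, which with the (R)‑catalyst gives (S) at C2, after which the enamine closes onto the aryl aldehyde and dehydration to the conjugated enal removes the two other sp3 centres.

**Step 4**
Reactants: 6 (2S)‑7‑(allyloxy)‑2‑[4‑(allyloxy)phenyl]‑2H‑chromene‑3‑carbaldehyde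
Product: 7 (2S)‑7‑(allyloxy)‑2‑[4‑(allyloxy)phenyl]‑2H‑chromene‑3‑carboxylic acid
Conditions: NaClO2 (3 equiv), NaH2PO4 (3 equiv), 2‑methyl‑2‑butene (20 equiv), t‑BuOH/THF/H2O, 0 °C → rt, 3 h
Reagents that add atoms: sodium chlorite ([Na+].[O-]Cl=O)
Why: Pinnick oxidation converts the enal to the acid while the alkene scavenger removes HOCl, so the allyl ethers, the electron‑rich rings and the C2 centre (no enolisable position) are untouched.

**Step 5**
Reactants: 7 (2S)‑7‑(allyloxy)‑2‑[4‑(allyloxy)phenyl]‑2H‑chromene‑3‑carboxylic acid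
Product: 8 (2S)‑7‑(allyloxy)‑2‑[4‑(allyloxy)phenyl]‑3‑bromo‑2H‑chromene
Conditions: NBS (1.05 equiv), LiOAc (0.2 equiv), MeCN/H2O 97:3, 0 °C → rt, 30 min, dark
Reagents that add atoms: N‑bromosuccinimide (O=C1CCC(=O)N1Br)
Why: Catalytic Hunsdiecker bromodecarboxylation in which Br+ adds at C3 because the 2,4‑dioxygenated benzo ring stabilises the benzylic cation at C4, and loss of CO2 restores the C3=C4 bond with bromine at C3 without involving C2.

**Step 6**
Reactants: 9 3‑bromo‑4‑hydroxybenzaldehyde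
Product: 10 4‑hydroxy‑3‑(4,4,5,5‑tetramethyl‑1,3,2‑dioxaborolan‑2‑yl)benzaldehyde
Conditions: B2pin2 (1.3 equiv), PdCl2(dppf) (5 mol %), KOAc (3 equiv), 1,4‑dioxane, 85 °C, 12 h
Reagents that add atoms: bis(pinacolato)diboron (CC1(C)OB(OC1(C)C)B1OC(C)(C)C(C)(C)O1)
Why: Miyaura borylation of the aryl bromide, in which the weak base KOAc tolerates the free phenol and the aldehyde; borylating before allylation keeps the allyl ether away from B2pin2 and palladium.

**Step 7**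
Reactants: 10 4‑hydroxy‑3‑(4,4,5,5‑tetramethyl‑1,3,2‑dioxaborolan‑2‑yl)benzaldehyde
Product: 11 4‑(allyloxy)‑3‑(4,4,5,5‑tetramethyl‑1,3,2‑dioxaborolan‑2‑yl)benzaldehyde
Conditions: allyl bromide (1.2 equiv), K2CO3 (1.5 equiv), DMF, rt, 4 h
Reagents that add atoms: allyl bromide (C=CCBr)
Why: Williamson etherification of the acidic para‑formyl phenol; the pinacol boronate survives carbonate in dry DMF at rt.

**Step 8**
Reactants: 8 (2S)‑7‑(allyloxy)‑2‑[4‑(allyloxy)phenyl]‑3‑bromo‑2H‑chromene; 11 4‑(allyloxy)‑3‑(4,4,5,5‑tetramethyl‑1,3,2‑dioxaborolan‑2‑yl)benzaldehyde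
Product: 12 4‑(allyloxy)‑3‑[(2S)‑7‑(allyloxy)‑2‑[4‑(allyloxy)phenyl]‑2H‑chromen‑3‑yl]benzaldehyde
Conditions: Pd(OAc)2 (5 mol %), SPhos (10 mol %), K3PO4 (3 equiv), THF/H2O 10:1, 50 °C, 6 h
Reagents that add atoms: none
Why: Suzuki–Miyaura coupling in which the bulky, electron‑rich SPhos ligand lets the hindered alkenyl bromide and the ortho‑alkoxy aryl boronate couple at 50 °C, a temperature at which the aryl allyl ethers and the C2 centre are not affected.

**Step 9**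
Reactants: 13 2',4'‑dihydroxyacetophenone
Product: 14 1‑[4‑(allyloxy)‑2‑hydroxyphenyl]ethan‑1‑one
Conditions: allyl bromide (1.1 equiv), K2CO3 (1.1 equiv), acetone, 50 °C, 8 h
Reagents that add atoms: allyl bromide (C=CCBr)
Why: Williamson etherification that is selective for the 4‑OH because the 2‑OH is chelated to the acetyl group.

**Step 10**
Reactants: 12 4‑(allyloxy)‑3‑[(2S)‑7‑(allyloxy)‑2‑[4‑(allyloxy)phenyl]‑2H‑chromen‑3‑yl]benzaldehyde; 14 1‑[4‑(allyloxy)‑2‑hydroxyphenyl]ethan‑1‑one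
Product: 16 (E)‑1‑[4‑(allyloxy)‑2‑hydroxyphenyl]‑3‑{4‑(allyloxy)‑3‑[(2S)‑7‑(allyloxy)‑2‑[4‑(allyloxy)phenyl]‑2H‑chromen‑3‑yl]phenyl}prop‑2‑en‑1‑one, via beta‑hydroxy ketone aldol adduct 15 (not isolated)
Conditions: KOH (6 equiv), EtOH/THF 4:1, 0 °C → rt, 24 h; then aq. NH4Cl to pH 6–7
Reagents that add atoms: none
Why: Claisen–Schmidt condensation in which the enolate of 14 adds to the non‑enolisable aldehyde 12 and E1cB dehydration gives the (E)‑enone; the O‑allyl group para to the formyl group prevents phenoxide deactivation, and the allyl ethers and the non‑acidic C2–H survive hydroxide.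

**Step 11**
Reactants: 16 (E)‑1‑[4‑(allyloxy)‑2‑hydroxyphenyl]‑3‑{4‑(allyloxy)‑3‑[(2S)‑7‑(allyloxy)‑2‑[4‑(allyloxy)phenyl]‑2H‑chromen‑3‑yl]phenyl}prop‑2‑en‑1‑one
Product: 17 (E)‑1‑(2,4‑dihydroxyphenyl)‑3‑{4‑hydroxy‑3‑[(2S)‑7‑hydroxy‑2‑(4‑hydroxyphenyl)‑2H‑chromen‑3‑yl]phenyl}prop‑2‑en‑1‑one (target)
Conditions: Pd(PPh3)4 (10 mol %), morpholine (20 equiv), degassed THF, rt, 2 h, dark
Reagents that add atoms: none
Why: Tsuji–Trost deallylation in which zerovalent palladium ionises the four terminal allyl aryl ethers and morpholine takes up the allyl groups at neutral pH, so the enone, the acid‑sensitive flavene and its C2 centre (whose ring C2–O bond is a hindered, internal allylic ether that does not ionise at rt) are preserved.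

**Compound list**
1 | 2,4‑dihydroxybenzaldehyde | O=Cc1ccc(O)cc1O | starting material
2 | 4‑(allyloxy)‑2‑hydroxybenzaldehyde | O=Cc1ccc(OCC=C)cc1O | intermediate
3 | (E)‑3‑(4‑hydroxyphenyl)prop‑2‑enal | O=C/C=C/c1ccc(O)cc1 | starting material
4 | (E)‑3‑[4‑(allyloxy)phenyl]prop‑2‑enal | O=C/C=C/c1ccc(OCC=C)cc1 | intermediate
5 | 7‑(allyloxy)‑2‑[4‑(allyloxy)phenyl]‑4‑hydroxy‑3,4‑dihydro‑2H‑chromene‑3‑carbaldehyde, C2 arranged in space as in 6 (letter R by CIP because C3 is sp3), C3 and C4 unassigned | O=CC1C(O)c2ccc(OCC=C)cc2O[C@H]1c1ccc(OCC=C)cc1 | intermediate (not isolated)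
6 | (2S)‑7‑(allyloxy)‑2‑[4‑(allyloxy)phenyl]‑2H‑chromene‑3‑carbaldehyde | O=CC1=Cc2ccc(OCC=C)cc2O[C@H]1c1ccc(OCC=C)cc1 | intermediate
7 | (2S)‑7‑(allyloxy)‑2‑[4‑(allyloxy)phenyl]‑2H‑chromene‑3‑carboxylic acid | OC(=O)C1=Cc2ccc(OCC=C)cc2O[C@H]1c1ccc(OCC=C)cc1 | intermediate
8 | (2S)‑7‑(allyloxy)‑2‑[4‑(allyloxy)phenyl]‑3‑bromo‑2H‑chromene | BrC1=Cc2ccc(OCC=C)cc2O[C@H]1c1ccc(OCC=C)cc1 | intermediate
9 | 3‑bromo‑4‑hydroxybenzaldehyde | O=Cc1ccc(O)c(Br)c1 | starting material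
10 | 4‑hydroxy‑3‑(4,4,5,5‑tetramethyl‑1,3,2‑dioxaborolan‑2‑yl)benzaldehyde | O=Cc1ccc(O)c(B2OC(C)(C)C(C)(C)O2)c1 | intermediate
11 | 4‑(allyloxy)‑3‑(4,4,5,5‑tetramethyl‑1,3,2‑dioxaborolan‑2‑yl)benzaldehyde | O=Cc1ccc(OCC=C)c(B2OC(C)(C)C(C)(C)O2)c1 | intermediate
12 | 4‑(allyloxy)‑3‑[(2S)‑7‑(allyloxy)‑2‑[4‑(allyloxy)phenyl]‑2H‑chromen‑3‑yl]benzaldehyde | O=Cc1ccc(OCC=C)c(C2=Cc3ccc(OCC=C)cc3O[C@H]2c2ccc(OCC=C)cc2)c1 | intermediate
13 | 2',4'‑dihydroxyacetophenone | CC(=O)c1ccc(O)cc1O | starting material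
14 | 1‑[4‑(allyloxy)‑2‑hydroxyphenyl]ethan‑1‑one | CC(=O)c1ccc(OCC=C)cc1O | intermediate
15 | 1‑[4‑(allyloxy)‑2‑hydroxyphenyl]‑3‑hydroxy‑3‑{4‑(allyloxy)‑3‑[(2S)‑7‑(allyloxy)‑2‑[4‑(allyloxy)phenyl]‑2H‑chromen‑3‑yl]phenyl}propan‑1‑one (carbinol epimers) | O=C(CC(O)c1ccc(OCC=C)c(C2=Cc3ccc(OCC=C)cc3O[C@H]2c2ccc(OCC=C)cc2)c1)c1ccc(OCC=C)cc1O | intermediate (not isolated)
16 | (E)‑1‑[4‑(allyloxy)‑2‑hydroxyphenyl]‑3‑{4‑(allyloxy)‑3‑[(2S)‑7‑(allyloxy)‑2‑[4‑(allyloxy)phenyl]‑2H‑chromen‑3‑yl]phenyl}prop‑2‑en‑1‑one | O=C(/C=C/c1ccc(OCC=C)c(C2=Cc3ccc(OCC=C)cc3O[C@H]2c2ccc(OCC=C)cc2)c1)c1ccc(OCC=C)cc1O | intermediate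
17 | (E)‑1‑(2,4‑dihydroxyphenyl)‑3‑{4‑hydroxy‑3‑[(2S)‑7‑hydroxy‑2‑(4‑hydroxyphenyl)‑2H‑chromen‑3‑yl]phenyl}prop‑2‑en‑1‑one | O=C(/C=C/c1ccc(O)c(C2=Cc3ccc(O)cc3O[C@H]2c2ccc(O)cc2)c1)c1ccc(O)cc1O | target

**Step count**
Total: 11 steps. Longest linear sequence: 7 steps (1 → 3 → 4 → 5 → 8 → 10 → 11).

**Three steps most likely to fail**

Step 3. Both partners are electron‑rich, so iminium formation and the oxa‑Michael step are slow and reversible, and long contact of 6 with the amine can erode ee through the dienamine. The fallback sets out from 2 and 4 and comes back at 7. The same condensation is run with an achiral base (K2CO3, 1,4‑dioxane, 80 °C) to give racemic 7‑(allyloxy)‑2‑[4‑(allyloxy)phenyl]‑2H‑chromene‑3‑carbaldehyde F1. Pinnick oxidation as in step 4 gives the racemic carboxylic acid F2. Half an equivalent of 1‑phenylethylamine (the enantiomer that precipitates the 2S acid) in EtOH/EtOAc crystallises the less soluble diastereomeric salt, 1‑phenylethylammonium (2S)‑chromene‑3‑carboxylate F3. Partition between cold aqueous citric acid and EtOAc releases 7. A scalemic acid from a partly selective step 3 is upgraded the same way.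

Step 5. NBS may brominate the resorcinol‑type ring at C6/C8 or attack the allyl alkenes instead of effecting ipso‑bromodecarboxylation. The fallback sets out from 7 and comes back at 12. Curtius rearrangement (DPPA, Et3N, toluene, rt then 80 °C) takes 7 through the acyl azide F4 to the 3‑isocyanato‑2H‑chromene F5, neither isolated. Hydrolysis (THF, aq. HCl, rt) gives (2S)‑7‑(allyloxy)‑2‑[4‑(allyloxy)phenyl]chroman‑3‑one F6. Kinetic deprotonation at the benzylic C4 methylene (KN(SiMe3)2, THF, −78 °C) and trapping with PhNTf2 gives the 2H‑chromen‑3‑yl triflate F7, which is coupled with 11 under the step 8 conditions to give 12. C2 of F6 is alpha to the ketone, so ee is checked after triflation.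

Step 8. The coupling joins a hindered alkenyl bromide to an ortho‑alkoxy aryl boronate that can protodeboronate, and zerovalent palladium may start to cleave the allyl ether para to the formyl group. The fallback sets out from 8 and 9 and comes back at 12, bypassing steps 6 and 7 by reversing the polarity of the coupling. Miyaura borylation of 8 (B2pin2, PdCl2(dppf), KOAc, 1,4‑dioxane, 70 °C) gives the chromen‑3‑yl pinacol boronate F8. O‑Allylation of 9 (allyl bromide, K2CO3, acetone) gives 4‑(allyloxy)‑3‑bromobenzaldehyde F9. Suzuki coupling of F8 with F9 (Pd(OAc)2, SPhos, K3PO4, THF/H2O, 50 °C) gives 12.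

**Further compounds**
F1 | step 3 | racemic 7‑(allyloxy)‑2‑[4‑(allyloxy)phenyl]‑2H‑chromene‑3‑carbaldehyde | O=CC1=Cc2ccc(OCC=C)cc2OC1c1ccc(OCC=C)cc1
F2 | step 3 | racemic 7‑(allyloxy)‑2‑[4‑(allyloxy)phenyl]‑2H‑chromene‑3‑carboxylic acid | OC(=O)C1=Cc2ccc(OCC=C)cc2OC1c1ccc(OCC=C)cc1
F3 | step 3 | 1‑phenylethylammonium (2S)‑7‑(allyloxy)‑2‑[4‑(allyloxy)phenyl]‑2H‑chromene‑3‑carboxylate (amine stereocentre left unspecified in the SMILES) | CC([NH3+])c1ccccc1.[O-]C(=O)C1=Cc2ccc(OCC=C)cc2O[C@H]1c1ccc(OCC=C)cc1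
F4 | step 5 | (2S)‑7‑(allyloxy)‑2‑[4‑(allyloxy)phenyl]‑2H‑chromene‑3‑carbonyl azide | [N-]=[N+]=NC(=O)C1=Cc2ccc(OCC=C)cc2O[C@H]1c1ccc(OCC=C)cc1
F5 | step 5 | (2S)‑7‑(allyloxy)‑2‑[4‑(allyloxy)phenyl]‑3‑isocyanato‑2H‑chromene | O=C=NC1=Cc2ccc(OCC=C)cc2O[C@H]1c1ccc(OCC=C)cc1
F6 | step 5 | (2S)‑7‑(allyloxy)‑2‑[4‑(allyloxy)phenyl]chroman‑3‑one | O=C1Cc2ccc(OCC=C)cc2O[C@H]1c1ccc(OCC=C)cc1
F7 | step 5 | (2S)‑7‑(allyloxy)‑2‑[4‑(allyloxy)phenyl]‑2H‑chromen‑3‑yl trifluoromethanesulfonate | O=S(=O)(OC1=Cc2ccc(OCC=C)cc2O[C@H]1c1ccc(OCC=C)cc1)C(F)(F)F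
F8 | step 8 | 2‑[(2R)‑7‑(allyloxy)‑2‑[4‑(allyloxy)phenyl]‑2H‑chromen‑3‑yl]‑4,4,5,5‑tetramethyl‑1,3,2‑dioxaborolane (same spatial arrangement at C2 as 8; the letter changes because boron ranks below carbon) | CC1(C)OB(OC1(C)C)C1=Cc2ccc(OCC=C)cc2O[C@H]1c1ccc(OCC=C)cc1
F9 | step 8 | 4‑(allyloxy)‑3‑bromobenzaldehyde | O=Cc1ccc(OCC=C)c(Br)c1
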